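**Plan**

- Retrosynthesis: CHO and the diaryl ketone are taken back to a phthalide, and that to a benzodioxinone with a silylated carbinol on C1'. Ring B is then cut at C1'–C2' (aldol), the chain at C6'–C1' and C4'–C5' (two Claisen acylations), and ring A at the aryl–carbinol bond and at C3–Cl.
- Enabling feature: ring B has the carboxyl-derived carbon on C2', oxygens on the alternate carbons C3' and C5', the prenyl group on C6' and the ketone-bearing carbon at C1'. This is the pattern of a folded 3,5,7-tricarbonyl ester whose terminal ketone carbon is C1' and whose prenylated carbon lies between two ketones.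
- Forward: ring A is chlorinated and given a two-carbon mandelate arm, the dioxinone is acylated with the hexenoyl chloride, and the two fragments are joined by a second acylation. Ring B is then closed by aldol aromatization, and a lactone/diol redox sequence sets C=O and CHO last.
- Stereochemistry: the target is achiral. The benzylic carbinol centre is carried as a racemate and erased on oxidation, and the prenyl alkene has no geometry.

Key step: step 8

Remark: every compound with the benzylic carbinol centre is racemic; 14 and 15 are diastereomer (and tautomer) mixtures, which is of no consequence.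

**Route**

Step 1
Reactants: 1 3-methoxy-5-methylphenol
Product: 2 2-chloro-5-methoxy-3-methylphenol
Conditions: SO2Cl2 (1.0 equiv), 2,2,6,6-tetramethylpiperidine (5 mol %), toluene, 0 °C to rt
Reagents that add atoms: sulfuryl chloride, O=S(=O)(Cl)Cl
Why: Amine-catalysed ortho-chlorination of a phenol (electrophilic aromatic substitution through an N-chloroamine hydrogen-bonded to the OH) should place chlorine on the ortho carbon that is also para to OMe, because both directing effects converge there and not on the doubly flanked carbon between OH and OMe or on the para carbon.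

Step 2
Reactants: 2 2-chloro-5-methoxy-3-methylphenol; 3 ethyl glyoxylate
Product: 5 ethyl 2-(3-chloro-2-hydroxy-6-methoxy-4-methylphenyl)-2-hydroxyacetate (racemic), via bromomagnesium phenoxide 4 (not isolated)
Conditions: EtMgBr (1.0 equiv), Et2O, 0 °C; solvent exchanged for CH2Cl2; freshly distilled 3, rt; aq. NH4Cl
Reagents that add atoms: none
Why: Ortho-specific Friedel–Crafts hydroxyalkylation of a magnesium phenoxide by a glyoxylate runs through a six-membered chelate in a non-coordinating solvent, and with one ortho position blocked by chlorine the only site left is the carbon between OH and OMe; the new carbinol centre forms as a racemate.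

Step 3
Reactants: 5 ethyl 2-(3-chloro-2-hydroxy-6-methoxy-4-methylphenyl)-2-hydroxyacetate
Product: 6 ethyl 2-(tert-butyldimethylsilyloxy)-2-[2-(tert-butyldimethylsilyloxy)-3-chloro-6-methoxy-4-methylphenyl]acetate (racemic)
Conditions: TBSOTf (2.5 equiv), 2,6-lutidine, CH2Cl2, 0 °C to rt
Reagents that add atoms: tert-butyldimethylsilyl trifluoromethanesulfonate, CC(C)(C)[Si](C)(C)OS(=O)(=O)C(F)(F)F
Why: Silylation with a silyl triflate and a hindered pyridine base caps both the flanked phenol and the secondary α-hydroxy ester faster than the hydroxy ester can lactonize.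

Step 4
Reactants: 6 ethyl 2-(tert-butyldimethylsilyloxy)-2-[2-(tert-butyldimethylsilyloxy)-3-chloro-6-methoxy-4-methylphenyl]acetate
Product: 7 2-(tert-butyldimethylsilyloxy)-2-[2-(tert-butyldimethylsilyloxy)-3-chloro-6-methoxy-4-methylphenyl]-N-methoxy-N-methylacetamide (racemic)
Conditions: MeNH(OMe)·HCl, i-PrMgCl, THF, −20 °C to rt
Reagents that add atoms: N,O-dimethylhydroxylamine hydrochloride, CNOC.Cl
Why: Ester aminolysis by the chloromagnesium amide of N,O-dimethylhydroxylamine gives the Weinreb amide under conditions that aryl and alkyl silyl ethers tolerate.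

Step 5
Reactants: 8 5-methylhex-4-enoic acid
Product: 9 5-methylhex-4-enoyl chloride
Conditions: (COCl)2, DMF (cat.), CH2Cl2, 0 °C to rt; concentrated and used crude
Reagents that add atoms: oxalyl chloride, O=C(Cl)C(=O)Cl
Why: Acid chloride formation through the catalytic chloroiminium species is standard, and the trisubstituted alkene is inert under these conditions.

Step 6
Reactants: 9 5-methylhex-4-enoyl chloride; 10 2,2,6-trimethyl-4H-1,3-dioxin-4-one
Product: 12 2,2-dimethyl-6-(6-methyl-2-oxohept-5-enyl)-4H-1,3-dioxin-4-one, via lithium dienolate 11 (not isolated)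
Conditions: 10 (2 equiv), LiN(SiMe3)2 (2 equiv), THF, −78 °C; then 9 (1 equiv), −78 to −40 °C; aq. NH4Cl
Reagents that add atoms: none
Why: Vinylogous Claisen acylation of the dioxinone dienolate occurs at its terminal (6-methyl) carbon, with the second equivalent of dienolate absorbing the acidity of the β-keto product.

Step 7
Reactants: 12 2,2-dimethyl-6-(6-methyl-2-oxohept-5-enyl)-4H-1,3-dioxin-4-one; 7 the Weinreb amide of step 4
Product: 14 6-{5-[2-(tert-butyldimethylsilyloxy)-3-chloro-6-methoxy-4-methylphenyl]-5-(tert-butyldimethylsilyloxy)-3-(3-methylbut-2-enyl)-2,4-dioxopentyl}-2,2-dimethyl-4H-1,3-dioxin-4-one (diastereomer mixture), via dilithium dianion 13 (not isolated)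
Conditions: 12 (1.3 equiv), LiN(i-Pr)2 (2.7 equiv), THF, −78 °C; then 7 (1.0 equiv), −78 to −20 °C; aq. NH4Cl
Reagents that add atoms: none
Why: Claisen-type acylation of the keto-dioxinone dianion takes place at its more basic terminal carbanion (the carbon carrying the future prenyl group), and the chelated tetrahedral intermediate of the Weinreb amide prevents over-addition and proton transfer from the product; the two new stereocentres form unselectively and are both destroyed later.

Step 8
Reactants: 14 the diketo-dioxinone of step 7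
Product: 16 5-{(tert-butyldimethylsilyloxy)[2-(tert-butyldimethylsilyloxy)-3-chloro-6-methoxy-4-methylphenyl]methyl}-7-hydroxy-2,2-dimethyl-6-(3-methylbut-2-enyl)-4H-1,3-benzodioxin-4-one (racemic), via cyclic aldol adduct 15 (not isolated)
Conditions: Et3N (5 equiv), CH2Cl2, rt; volatiles removed; then pyridinium p-toluenesulfonate (cat.), CH2Cl2, rt
Reagents that add atoms: none
Why: Et3N removes a proton from the methylene between the dioxinone and the C5' ketone, and the α-carbon of the resulting extended dienolate (dioxinone C5, future C2') adds to the ketone next to the silylated carbinol (future C1') to give aldol 15; loss of water and enolization of the C5' carbonyl then aromatize ring B, the mild acid completing the dehydration. The closest known reaction type is the base-mediated aldol cycloaromatization of diketo-dioxinones (masked 3,5,7-triketo esters) to acetonide-protected resorcylates. Ring B closes in a 6-(enolexo)-exo-trig mode. No lasting stereocentre is made: the centres of the 1,3-diketone and of the aldol adduct vanish on aromatization and the racemic carbinol is untouched. The step needs aldol and not Claisen folding, and C- and not O-cyclization; this is secured because the prenylated central carbon would become quaternary and non-aromatizable in the Claisen mode, the dioxinone carbonyl is a poor electrophile, and only the C2'-to-C1' addition gives a six-membered carbocycle. The prenyl group therefore arrives at C6' without any aromatic C-prenylation, and the carboxyl carbon stays masked as the acetonide lactone of the C3' phenol.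

Step 9
Reactants: 16 the benzodioxinone of step 8
Product: 18 3-(3-chloro-2-hydroxy-6-methoxy-4-methylphenyl)-5,7-dihydroxy-4-(3-methylbut-2-enyl)-2-benzofuran-1(3H)-one (racemic), via desilylated carbinol 17 (not isolated)
Conditions: Bu4NF (4 equiv), THF, 0 °C to rt; aq. NH4Cl
Reagents that add atoms: none
Why: Fluoride cleaves both silyl ethers, and the freed benzylic alkoxide attacks the neighbouring dioxinone carbonyl in a 5-exo-trig acyl substitution that expels acetone and the C3' phenoxide (desilylation–translactonization to the phthalide).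

Step 10
Reactants: 18 the phthalide triol of step 9
Product: 19 5,7-bis(tert-butyldimethylsilyloxy)-3-[2-(tert-butyldimethylsilyloxy)-3-chloro-6-methoxy-4-methylphenyl]-4-(3-methylbut-2-enyl)-2-benzofuran-1(3H)-one (racemic)
Conditions: TBSOTf (4 equiv), 2,6-lutidine, CH2Cl2, 0 °C to rt
Reagents that add atoms: tert-butyldimethylsilyl trifluoromethanesulfonate, CC(C)(C)[Si](C)(C)OS(=O)(=O)C(F)(F)F
Why: Exhaustive silylation with the silyl triflate masks all three phenols, including the hydrogen-bonded one next to the lactone carbonyl, so that the following oxidation with activated DMSO is not diverted by free phenols.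

Step 11
Reactants: 19 the tris-silylated phthalide of step 10
Product: 20 [2-(tert-butyldimethylsilyloxy)-3-chloro-6-methoxy-4-methylphenyl][3,5-bis(tert-butyldimethylsilyloxy)-2-(hydroxymethyl)-6-(3-methylbut-2-enyl)phenyl]methanol (racemic)
Conditions: i-Bu2AlH (4 equiv), CH2Cl2, −78 to 0 °C; aq. KNaC4H4O6
Reagents that add atoms: none
Why: Hydride reduction of the phthalide past the lactol stage gives the 1,4-diol, and the weakly nucleophilic aluminium alkoxides should leave the aryl silyl ethers in place and not provoke silyl migration.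

Step 12
Reactants: 20 the diol of step 11
Product: 22 4,6-bis(tert-butyldimethylsilyloxy)-2-[2-(tert-butyldimethylsilyloxy)-3-chloro-6-methoxy-4-methylbenzoyl]-3-(3-methylbut-2-enyl)benzaldehyde, via bis(alkoxysulfonium) salt 21 (not isolated)
Conditions: (COCl)2 (4 equiv), DMSO (8 equiv), CH2Cl2, −78 °C; 20, −78 to −60 °C; then Et3N (12 equiv), −78 to 0 °C
Reagents that add atoms: none
Why: In the Swern oxidation both hydroxyls are converted into alkoxysulfonium ions before base is added, so the hydroxy aldehyde that would close to a lactol and be oxidized back to the phthalide is never present, as in the oxidation of 1,2-benzenedimethanols to phthalaldehydes.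

Step 13
Reactants: 22 the tris-silylated keto aldehyde of step 12
Product: 23 Pestalone F, 2-(3-chloro-2-hydroxy-6-methoxy-4-methylbenzoyl)-4,6-dihydroxy-3-(3-methylbut-2-enyl)benzaldehyde
Conditions: HF·pyridine, THF/pyridine, 0 °C to rt
Reagents that add atoms: none
Why: Mildly acidic fluoride removes the three aryl silyl ethers without the base that could trigger Cannizzaro–Tishchenko isomerization of the ortho-aroylbenzaldehyde to the phthalide, and is too weak an acid to cyclize the ortho-prenyl phenol.

**Compound list**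

1 | 3-methoxy-5-methylphenol | COc1cc(C)cc(O)c1 | starting material
2 | 2-chloro-5-methoxy-3-methylphenol | COc1cc(C)c(Cl)c(O)c1 | intermediate
3 | ethyl glyoxylate (ethyl 2-oxoacetate) | CCOC(=O)C=O | starting material
4 | bromomagnesium 2-chloro-5-methoxy-3-methylphenoxide | COc1cc(C)c(Cl)c(O[Mg]Br)c1 | intermediate
5 | ethyl 2-(3-chloro-2-hydroxy-6-methoxy-4-methylphenyl)-2-hydroxyacetate (racemic) | CCOC(=O)C(O)c1c(OC)cc(C)c(Cl)c1O | intermediate
6 | ethyl 2-(tert-butyldimethylsilyloxy)-2-[2-(tert-butyldimethylsilyloxy)-3-chloro-6-methoxy-4-methylphenyl]acetate (racemic) | CCOC(=O)C(O[Si](C)(C)C(C)(C)C)c1c(OC)cc(C)c(Cl)c1O[Si](C)(C)C(C)(C)C | intermediate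
7 | 2-(tert-butyldimethylsilyloxy)-2-[2-(tert-butyldimethylsilyloxy)-3-chloro-6-methoxy-4-methylphenyl]-N-methoxy-N-methylacetamide (racemic) | CON(C)C(=O)C(O[Si](C)(C)C(C)(C)C)c1c(OC)cc(C)c(Cl)c1O[Si](C)(C)C(C)(C)C | intermediate
8 | 5-methylhex-4-enoic acid | CC(C)=CCCC(=O)O | starting material
9 | 5-methylhex-4-enoyl chloride | CC(C)=CCCC(=O)Cl | intermediate
10 | 2,2,6-trimethyl-4H-1,3-dioxin-4-one | CC1=CC(=O)OC(C)(C)O1 | starting material
11 | lithium dienolate of 10 (lithium 2,2-dimethyl-6-methylidene-6H-1,3-dioxin-4-olate) | C=C1C=C(O[Li])OC(C)(C)O1 | intermediate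
12 | 2,2-dimethyl-6-(6-methyl-2-oxohept-5-enyl)-4H-1,3-dioxin-4-one | CC(C)=CCCC(=O)CC1=CC(=O)OC(C)(C)O1 | intermediate
13 | dilithium dianion of 12 (dioxinone dienolate plus ketone enolate toward C3 of the side chain) | CC(C)=CCC=C(O[Li])C=C1C=C(O[Li])OC(C)(C)O1 | intermediate
14 | 6-{5-[2-(tert-butyldimethylsilyloxy)-3-chloro-6-methoxy-4-methylphenyl]-5-(tert-butyldimethylsilyloxy)-3-(3-methylbut-2-enyl)-2,4-dioxopentyl}-2,2-dimethyl-4H-1,3-dioxin-4-one (diastereomer mixture) | CC1(C)OC(=O)C=C(CC(=O)C(CC=C(C)C)C(=O)C(O[Si](C)(C)C(C)(C)C)c2c(OC)cc(C)c(Cl)c2O[Si](C)(C)C(C)(C)C)O1 | intermediate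
15 | 5-{(tert-butyldimethylsilyloxy)[2-(tert-butyldimethylsilyloxy)-3-chloro-6-methoxy-4-methylphenyl]methyl}-5-hydroxy-2,2-dimethyl-6-(3-methylbut-2-enyl)-4a,5-dihydro-4H-1,3-benzodioxine-4,7(6H)-dione (cyclic aldol adduct, diastereomer mixture) | CC1(C)OC(=O)C2C(=CC(=O)C(CC=C(C)C)C2(O)C(O[Si](C)(C)C(C)(C)C)c3c(OC)cc(C)c(Cl)c3O[Si](C)(C)C(C)(C)C)O1 | intermediate
16 | 5-{(tert-butyldimethylsilyloxy)[2-(tert-butyldimethylsilyloxy)-3-chloro-6-methoxy-4-methylphenyl]methyl}-7-hydroxy-2,2-dimethyl-6-(3-methylbut-2-enyl)-4H-1,3-benzodioxin-4-one (racemic) | CC1(C)Oc2cc(O)c(CC=C(C)C)c(C(O[Si](C)(C)C(C)(C)C)c3c(OC)cc(C)c(Cl)c3O[Si](C)(C)C(C)(C)C)c2C(=O)O1 | intermediate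
17 | 5-[(3-chloro-2-hydroxy-6-methoxy-4-methylphenyl)(hydroxy)methyl]-7-hydroxy-2,2-dimethyl-6-(3-methylbut-2-enyl)-4H-1,3-benzodioxin-4-one (racemic) | CC1(C)Oc2cc(O)c(CC=C(C)C)c(C(O)c3c(OC)cc(C)c(Cl)c3O)c2C(=O)O1 | intermediate
18 | 3-(3-chloro-2-hydroxy-6-methoxy-4-methylphenyl)-5,7-dihydroxy-4-(3-methylbut-2-enyl)-2-benzofuran-1(3H)-one (racemic) | COc1cc(C)c(Cl)c(O)c1C2OC(=O)c3c(O)cc(O)c(CC=C(C)C)c23 | intermediate
19 | 5,7-bis(tert-butyldimethylsilyloxy)-3-[2-(tert-butyldimethylsilyloxy)-3-chloro-6-methoxy-4-methylphenyl]-4-(3-methylbut-2-enyl)-2-benzofuran-1(3H)-one (racemic) | COc1cc(C)c(Cl)c(O[Si](C)(C)C(C)(C)C)c1C2OC(=O)c3c(O[Si](C)(C)C(C)(C)C)cc(O[Si](C)(C)C(C)(C)C)c(CC=C(C)C)c23 | intermediate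
20 | [2-(tert-butyldimethylsilyloxy)-3-chloro-6-methoxy-4-methylphenyl][3,5-bis(tert-butyldimethylsilyloxy)-2-(hydroxymethyl)-6-(3-methylbut-2-enyl)phenyl]methanol (racemic) | COc1cc(C)c(Cl)c(O[Si](C)(C)C(C)(C)C)c1C(O)c1c(CO)c(O[Si](C)(C)C(C)(C)C)cc(O[Si](C)(C)C(C)(C)C)c1CC=C(C)C | intermediate
21 | bis(dimethylsulfonio) ether of diol 20, dichloride (both hydroxyls as O–S+Me2; racemic) | COc1cc(C)c(Cl)c(O[Si](C)(C)C(C)(C)C)c1C(O[S+](C)C)c1c(CO[S+](C)C)c(O[Si](C)(C)C(C)(C)C)cc(O[Si](C)(C)C(C)(C)C)c1CC=C(C)C.[Cl-].[Cl-] | intermediate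
22 | 4,6-bis(tert-butyldimethylsilyloxy)-2-[2-(tert-butyldimethylsilyloxy)-3-chloro-6-methoxy-4-methylbenzoyl]-3-(3-methylbut-2-enyl)benzaldehyde | COc1cc(C)c(Cl)c(O[Si](C)(C)C(C)(C)C)c1C(=O)c1c(C=O)c(O[Si](C)(C)C(C)(C)C)cc(O[Si](C)(C)C(C)(C)C)c1CC=C(C)C | intermediate
23 | Pestalone F, 2-(3-chloro-2-hydroxy-6-methoxy-4-methylbenzoyl)-4,6-dihydroxy-3-(3-methylbut-2-enyl)benzaldehyde | COc1cc(C)c(Cl)c(O)c1C(=O)c1c(C=O)c(O)cc(O)c1CC=C(C)C | target

**Summary**

Total step count: 13. Longest linear sequence: 11 steps (1 → 2 → 5 → 6 → 7 → 14 → 16 → 18 → 19 → 20 → 22 → 23); the dioxinone branch (8 → 9 → 12) adds two steps and joins at step 7.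

Steps most likely to fail:

Step 7. The secondary carbanion of the dianion may acylate the hindered amide carbonyl too slowly, so that proton transfer from the α-position of the amide or attack at its N-methoxy group takes over. The fallback sets out from ester 6 and keto-dioxinone 12 and returns at 14. Ester 6 would be reduced with i-Bu2AlH (CH2Cl2, −78 °C) to 2-(tert-butyldimethylsilyloxy)-2-[2-(tert-butyldimethylsilyloxy)-3-chloro-6-methoxy-4-methylphenyl]acetaldehyde F1. Dianion 13, made from 12 as in step 7, should add to this smaller and more electrophilic carbonyl at −78 °C to give the aldol 6-{5-[2-(tert-butyldimethylsilyloxy)-3-chloro-6-methoxy-4-methylphenyl]-5-(tert-butyldimethylsilyloxy)-4-hydroxy-3-(3-methylbut-2-enyl)-2-oxopentyl}-2,2-dimethyl-4H-1,3-dioxin-4-one F2 as a diastereomer mixture. Oxidation of the β-hydroxy ketone with Dess–Martin periodinane (NaHCO3, CH2Cl2) would then give 14.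

Step 8. Aldol addition to the ketone flanked by the silylated carbinol and the prenylated carbon may be too slow under amine catalysis, leaving room for O-cyclization or decomposition of the diketone. The fallback sets out from 14 and returns at 18. Heating 14 in toluene at 110 °C with methanol would open the dioxinone by cycloreversion with loss of acetone and trap the acylketene as methyl 8-[2-(tert-butyldimethylsilyloxy)-3-chloro-6-methoxy-4-methylphenyl]-8-(tert-butyldimethylsilyloxy)-6-(3-methylbut-2-enyl)-3,5,7-trioxooctanoate F3. In this open chain the true β-keto ester methylene C2 is a freer and stronger nucleophile for the same C2-to-C7 (C2'–C1') aldol closure. Cs2CO3 in MeOH followed by HCl in MeOH should aromatize it and at the same time remove the phenolic silyl group of ring A, giving methyl 2-[(tert-butyldimethylsilyloxy)(3-chloro-2-hydroxy-6-methoxy-4-methylphenyl)methyl]-4,6-dihydroxy-3-(3-methylbut-2-enyl)benzoate F4. Bu4NF in THF would then free the carbinol, which lactonizes onto the methyl ester to give 18.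

Step 12. The tetra-ortho-substituted benzhydrol may be activated incompletely, so that the primary aldehyde forms first and closes onto the free secondary hydroxyl to a lactol that is oxidized back to the phthalide; ionization of the electron-rich benzylic alkoxysulfonium ions is a second leak. The fallback sets out from 20 and returns at 22. Et3SiCl and imidazole (CH2Cl2, −20 °C) should silylate only the primary hydroxyl to give [2-(tert-butyldimethylsilyloxy)-3-chloro-6-methoxy-4-methylphenyl]{3,5-bis(tert-butyldimethylsilyloxy)-6-(3-methylbut-2-enyl)-2-[(triethylsilyloxy)methyl]phenyl}methanol F5. Dess–Martin periodinane would oxidize the benzhydrol to [2-(tert-butyldimethylsilyloxy)-3-chloro-6-methoxy-4-methylphenyl]{3,5-bis(tert-butyldimethylsilyloxy)-6-(3-methylbut-2-enyl)-2-[(triethylsilyloxy)methyl]phenyl}methanone F6. Pyridinium p-toluenesulfonate in MeOH/CH2Cl2 at 0 °C would remove only the triethylsilyl group to give [2-(tert-butyldimethylsilyloxy)-3-chloro-6-methoxy-4-methylphenyl][3,5-bis(tert-butyldimethylsilyloxy)-2-(hydroxymethyl)-6-(3-methylbut-2-enyl)phenyl]methanone F7. A second Dess–Martin oxidation, now with the ketone already in place so that no oxidizable lactol can form, would give 22.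

Further compounds
F1 | step 7 | 2-(tert-butyldimethylsilyloxy)-2-[2-(tert-butyldimethylsilyloxy)-3-chloro-6-methoxy-4-methylphenyl]acetaldehyde (racemic) | O=CC(O[Si](C)(C)C(C)(C)C)c1c(OC)cc(C)c(Cl)c1O[Si](C)(C)C(C)(C)C
F2 | step 7 | 6-{5-[2-(tert-butyldimethylsilyloxy)-3-chloro-6-methoxy-4-methylphenyl]-5-(tert-butyldimethylsilyloxy)-4-hydroxy-3-(3-methylbut-2-enyl)-2-oxopentyl}-2,2-dimethyl-4H-1,3-dioxin-4-one (diastereomer mixture) | CC1(C)OC(=O)C=C(CC(=O)C(CC=C(C)C)C(O)C(O[Si](C)(C)C(C)(C)C)c2c(OC)cc(C)c(Cl)c2O[Si](C)(C)C(C)(C)C)O1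
F3 | step 8 | methyl 8-[2-(tert-butyldimethylsilyloxy)-3-chloro-6-methoxy-4-methylphenyl]-8-(tert-butyldimethylsilyloxy)-6-(3-methylbut-2-enyl)-3,5,7-trioxooctanoate (diastereomer mixture) | COC(=O)CC(=O)CC(=O)C(CC=C(C)C)C(=O)C(O[Si](C)(C)C(C)(C)C)c1c(OC)cc(C)c(Cl)c1O[Si](C)(C)C(C)(C)C
F4 | step 8 | methyl 2-[(tert-butyldimethylsilyloxy)(3-chloro-2-hydroxy-6-methoxy-4-methylphenyl)methyl]-4,6-dihydroxy-3-(3-methylbut-2-enyl)benzoate (racemic) | COC(=O)c1c(O)cc(O)c(CC=C(C)C)c1C(O[Si](C)(C)C(C)(C)C)c1c(OC)cc(C)c(Cl)c1O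
F5 | step 12 | [2-(tert-butyldimethylsilyloxy)-3-chloro-6-methoxy-4-methylphenyl]{3,5-bis(tert-butyldimethylsilyloxy)-6-(3-methylbut-2-enyl)-2-[(triethylsilyloxy)methyl]phenyl}methanol (racemic) | CC[Si](CC)(CC)OCc1c(O[Si](C)(C)C(C)(C)C)cc(O[Si](C)(C)C(C)(C)C)c(CC=C(C)C)c1C(O)c1c(OC)cc(C)c(Cl)c1O[Si](C)(C)C(C)(C)C
F6 | step 12 | [2-(tert-butyldimethylsilyloxy)-3-chloro-6-methoxy-4-methylphenyl]{3,5-bis(tert-butyldimethylsilyloxy)-6-(3-methylbut-2-enyl)-2-[(triethylsilyloxy)methyl]phenyl}methanone | CC[Si](CC)(CC)OCc1c(O[Si](C)(C)C(C)(C)C)cc(O[Si](C)(C)C(C)(C)C)c(CC=C(C)C)c1C(=O)c1c(OC)cc(C)c(Cl)c1O[Si](C)(C)C(C)(C)C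
F7 | step 12 | [2-(tert-butyldimethylsilyloxy)-3-chloro-6-methoxy-4-methylphenyl][3,5-bis(tert-butyldimethylsilyloxy)-2-(hydroxymethyl)-6-(3-methylbut-2-enyl)phenyl]methanone | OCc1c(O[Si](C)(C)C(C)(C)C)cc(O[Si](C)(C)C(C)(C)C)c(CC=C(C)C)c1C(=O)c1c(OC)cc(C)c(Cl)c1O[Si](C)(C)C(C)(C)C
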